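**Strategy.** The 7-oxabicyclo[2.2.1]heptane (C1–C6, O7) is disconnected at C1–C6. C1 is an ether carbon flanked by C2, the only ring carbon that carries the side chain; written as C1=C2 with the first side-chain carbon as an ester, this is a cyclic β-alkoxyacrylate. A 5-exo radical closure of a C4-bound two-carbon arm onto C1 of a 4,5-dihydrofuran-3-carboxylate therefore forges the quaternary bridgehead and the whole bicycle in one operation. The precursor has one stereocentre, C4, taken from C3 of (R)-linalool (vinyl = C5–C6). Exo-face conjugate methylation, coupling to an (S)-linalool-derived allylic chloride and bromoetherification complete the route.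

Key step: step 6

Remark: oxanorbornane numbering is C1 (bridgehead next to C2), C2 (side chain), C3 (methyl), C4 (bridgehead), C5, C6, O7. Assumption: (S)-(+)-linalool of high enantiomeric purity is taken as a commercial starting material, like (R)-(−)-linalool.

**Step 1**
Reactants: 1 (R)-(−)-linalool [(3R)-3,7-dimethylocta-1,6-dien-3-ol]
Product: 2 (5R)-5-methyl-5-vinyltetrahydrofuran-2-ol (lactol; both anomers)
Conditions: O3 (1 equiv), CH2Cl2/MeOH, pyridine, −78 °C; Me2S
Reagents that add atoms: ozone, [O-][O+]=O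
Why: Chemoselective ozonolysis of the electron-rich trisubstituted alkene (the vinyl group reacts much more slowly) with reductive work-up should give the hydroxy aldehyde, which closes to the lactol; the carbinol stereocentre (future C4) is untouched.

**Step 2**
Reactants: 2 (5R)-5-methyl-5-vinyltetrahydrofuran-2-ol
Product: 3 (5R)-5-methyl-5-vinyldihydrofuran-2(3H)-one
Conditions: TEMPO (cat.), PhI(OAc)2, CH2Cl2, rt
Reagents that add atoms: none
Why: Oxoammonium (TEMPO) oxidation of a lactol to the lactone, which touches neither the vinyl group nor the stereocentre.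

**Step 3**
Reactants: 3 (5R)-5-methyl-5-vinyldihydrofuran-2(3H)-one
Product: 5 (2R)-2,5-dimethyl-2-vinyl-2,3-dihydrofuran, via exocyclic enol ether 4 (not isolated)
Conditions: Cp2TiMe2, toluene, 70 °C; then pyridinium p-toluenesulfonate (cat.), CH2Cl2, rt
Reagents that add atoms: dimethyltitanocene, C[Ti](C)(C1C=CC=C1)C1C=CC=C1
Why: Petasis methylenation of the lactone carbonyl under neutral conditions, followed by acid-catalysed exo-to-endo isomerisation, should give the more stable trisubstituted cyclic enol ether without involving the quaternary C–O centre.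

**Step 4**
Reactants: 5 (2R)-2,5-dimethyl-2-vinyl-2,3-dihydrofuran
Product: 7 methyl (5R)-2,5-dimethyl-5-vinyl-4,5-dihydrofuran-3-carboxylate, via trichloromethyl ketone 6 (not isolated)
Conditions: Cl3CCOCl, pyridine, CH2Cl2, 0 °C → rt; then MeOH, K2CO3 (cat.), rt
Reagents that add atoms: trichloroacetyl chloride, ClC(=O)C(Cl)(Cl)Cl; methanol, CO
Why: Electrophilic C-acylation of the enol ether at its nucleophilic β-carbon followed by haloform-type methanolysis of the trichloromethyl ketone should give the cyclic β-alkoxyacrylate (vinylogous carbonate).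

**Step 5**
Reactants: 7 methyl (5R)-2,5-dimethyl-5-vinyl-4,5-dihydrofuran-3-carboxylate
Product: 9 methyl (5R)-5-(2-iodoethyl)-2,5-dimethyl-4,5-dihydrofuran-3-carboxylate, via B-alkyl-9-BBN adduct 8 (not isolated)
Conditions: 9-BBN, THF, 0 °C → rt; then NaOMe, I2, MeOH, 0 °C
Reagents that add atoms: iodine, II
Why: Anti-Markovnikov hydroboration of the only unhindered alkene (the tetrasubstituted acrylate alkene and the ester are inert to 9-BBN) and base-induced iodinolysis of the primary C–B bond should give the primary iodide.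

**Step 6**
Reactants: 9 methyl (5R)-5-(2-iodoethyl)-2,5-dimethyl-4,5-dihydrofuran-3-carboxylate
Product: 10 methyl (1R,4S)-1,4-dimethyl-7-oxabicyclo[2.2.1]heptane-2-carboxylate (mixture of C2 epimers)
Conditions: (Me3Si)3SiH, AIBN (cat.), toluene (0.01 M), 85 °C, slow addition of the silane
Reagents that add atoms: none
Why: The silyl radical abstracts iodine from 9 and the primary C6 radical adds 5-exo-trig to C1, the β-carbon of the cyclic β-alkoxyacrylate, giving the ester-stabilised C2 radical, which the silane reduces. The closest known reaction type is alkyl-radical cyclisation onto β-alkoxyacrylates for oxacycle synthesis, here across a ring as in the 2-(cyclopent-3-enyl)ethyl to 2-norbornyl radical closure. The new bond closes the second oxolane ring (O7–C4–C5–C6–C1) and with it the cyclohexane ring of the bicycle. The quaternary centre C1 is dictated by C4, because the two-carbon arm can reach C1 only on the face on which it is held; C2 forms as a mixture that step 7 erases. The step needs attack at C1 rather than C2 (which would give a 2-oxabicyclo[2.2.1]heptane) and closure before hydrogen transfer; the first is secured by acrylate polarity (nucleophilic radical, ester-stabilised adduct radical), the second by high dilution and slow addition of the poor hydrogen donor (Me3Si)3SiH.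

**Step 7**
Reactants: 10 methyl (1R,4S)-1,4-dimethyl-7-oxabicyclo[2.2.1]heptane-2-carboxylate
Product: 12 methyl (1R,4S)-1,4-dimethyl-7-oxabicyclo[2.2.1]hept-2-ene-2-carboxylate, via α-phenylselanyl ester 11 (not isolated)
Conditions: LiN(i-Pr)2, THF, −78 °C; PhSeBr, −78 °C; then H2O2, pyridine, CH2Cl2, 0 °C → rt
Reagents that add atoms: none
Why: Selenoxide syn-elimination (α-selenenylation of the ester enolate, kept at −78 °C so that it does not expel the bridging oxygen, then oxidation) should give the C2=C3 alkene, the only possible direction because C1 is quaternary.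

**Step 8**
Reactants: 12 methyl (1R,4S)-1,4-dimethyl-7-oxabicyclo[2.2.1]hept-2-ene-2-carboxylate
Product: 14 methyl (1R,2R,3R,4S)-1,3,4-trimethyl-7-oxabicyclo[2.2.1]heptane-2-carboxylate, via silyl ketene acetal 13 (not isolated)
Conditions: Me2CuLi, Me3SiCl, THF/Et2O, −78 °C; then dilute aq. HCl, 0 °C
Reagents that add atoms: lithium dimethylcuprate, [Li+].C[Cu-]C
Why: Silyl-chloride-accelerated cuprate conjugate addition should deliver the methyl group to C3 on the exo face (the oxygen-bridge side, away from the C5–C6 bridge), and exo protonation of the trapped silyl ketene acetal should place the ester endo (also the more stable trans arrangement), setting C3 and C2.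

**Step 9**
Reactants: 14 methyl (1R,2R,3R,4S)-1,3,4-trimethyl-7-oxabicyclo[2.2.1]heptane-2-carboxylate
Product: 15 [(1R,2S,3R,4S)-1,3,4-trimethyl-7-oxabicyclo[2.2.1]heptan-2-yl]methanol
Conditions: LiAlH4, Et2O, 0 °C
Reagents that add atoms: none
Why: Hydride reduction of the ester to the primary alcohol, which forms no enolate and leaves the ether bridge and all stereocentres intact.

**Step 10**
Reactants: 15 [(1R,2S,3R,4S)-1,3,4-trimethyl-7-oxabicyclo[2.2.1]heptan-2-yl]methanol
Product: 16 (1R,2R,3R,4S)-2-(iodomethyl)-1,3,4-trimethyl-7-oxabicyclo[2.2.1]heptane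
Conditions: I2, PPh3, imidazole, CH2Cl2, 0 °C → rt
Reagents that add atoms: iodine, II
Why: Appel-type iodination of a primary alcohol by SN2 displacement of the alkoxyphosphonium ion, which does not touch a stereocentre.

**Step 11**
Reactants: 17 (S)-(+)-linalool [(3S)-3,7-dimethylocta-1,6-dien-3-ol]
Product: 18 (2E,6S)-2,6-dimethylocta-2,7-diene-1,6-diol
Conditions: SeO2 (cat.), t-BuOOH, CH2Cl2, rt
Reagents that add atoms: tert-butyl hydroperoxide, CC(C)(C)OO
Why: Selenium dioxide allylic oxidation (ene reaction then [2,3]-sigmatropic shift) is selective for the (E)-methyl group of the trisubstituted alkene and leaves the carbinol stereocentre untouched.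

**Step 12**
Reactants: 18 (2E,6S)-2,6-dimethylocta-2,7-diene-1,6-diol
Product: 19 (3S,6E)-8-chloro-3,7-dimethylocta-1,6-dien-3-ol
Conditions: MsCl, LiCl, 2,4,6-collidine, DMF, 0 °C
Reagents that add atoms: lithium chloride, [Li+].[Cl-]
Why: Selective mesylation of the primary allylic alcohol and SN2 displacement by chloride without allylic transposition; the hindered tertiary alcohol does not react.

**Step 13**
Reactants: 16 (1R,2R,3R,4S)-2-(iodomethyl)-1,3,4-trimethyl-7-oxabicyclo[2.2.1]heptane; 19 (3S,6E)-8-chloro-3,7-dimethylocta-1,6-dien-3-ol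
Product: 22 (3S,6E)-3,7-dimethyl-9-[(1R,2R,3R,4S)-1,3,4-trimethyl-7-oxabicyclo[2.2.1]heptan-2-yl]nona-1,6-dien-3-ol, via Grignard reagent 20 (not isolated), via bromomagnesium alkoxide 21 (not isolated)
Conditions: Mg, Et2O, rt (on 16); MeMgBr (1 equiv), THF, −78 °C (on 19); then combined, Li2CuCl4 (cat.), THF, −78 → 0 °C; aq. NH4Cl
Reagents that add atoms: none
Why: Copper-catalysed coupling of a primary alkyl Grignard reagent with a primary allylic chloride should proceed by direct substitution with retention of the (E)-alkene, the tertiary alcohol being masked as its magnesium alkoxide.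

**Step 14**
Reactants: 22 (3S,6E)-3,7-dimethyl-9-[(1R,2R,3R,4S)-1,3,4-trimethyl-7-oxabicyclo[2.2.1]heptan-2-yl]nona-1,6-dien-3-ol
Product: 23 dactylopyranoid, (2S,3R,6S)-3-bromo-2,6-dimethyl-2-{2-[(1R,2R,3R,4S)-1,3,4-trimethyl-7-oxabicyclo[2.2.1]heptan-2-yl]ethyl}-6-vinyltetrahydro-2H-pyran
Conditions: 2,4,4,6-tetrabromocyclohexa-2,5-dienone, MeNO2, 0 °C → rt
Reagents that add atoms: 2,4,4,6-tetrabromocyclohexa-2,5-dienone, O=C1C(Br)=CC(Br)(Br)C=C1Br
Why: Bromonium-induced 6-endo (Markovnikov) bromoetherification adds Br and the tertiary hydroxyl anti across the (E)-alkene, which fixes the relative configuration of oxane C3 and C2; since the resident centres are remote, no strong facial preference is expected, so 23 should form together with its (2R,3S,6S) diastereomer and some oxolane regioisomer and be separated by chromatography.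

**Compound list**
1 | (R)-(−)-linalool | C=C[C@](C)(O)CCC=C(C)C | starting material
2 | (5R)-5-methyl-5-vinyltetrahydrofuran-2-ol | C=C[C@@]1(C)CCC(O)O1 | intermediate
3 | (5R)-5-methyl-5-vinyldihydrofuran-2(3H)-one | C=C[C@@]1(C)CCC(=O)O1 | intermediate
4 | (5R)-5-methyl-2-methylidene-5-vinyltetrahydrofuran | C=C[C@@]1(C)CCC(=C)O1 | intermediate
5 | (2R)-2,5-dimethyl-2-vinyl-2,3-dihydrofuran | C=C[C@@]1(C)CC=C(C)O1 | intermediate
6 | 2,2,2-trichloro-1-[(5R)-2,5-dimethyl-5-vinyl-4,5-dihydrofuran-3-yl]ethan-1-one | C=C[C@@]1(C)CC(C(=O)C(Cl)(Cl)Cl)=C(C)O1 | intermediate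
7 | methyl (5R)-2,5-dimethyl-5-vinyl-4,5-dihydrofuran-3-carboxylate | C=C[C@@]1(C)CC(C(=O)OC)=C(C)O1 | intermediate
8 | methyl (5S)-5-[2-(9-borabicyclo[3.3.1]nonan-9-yl)ethyl]-2,5-dimethyl-4,5-dihydrofuran-3-carboxylate | B1(C2CCCC1CCC2)CC[C@@]3(C)CC(C(=O)OC)=C(C)O3 | intermediate
9 | methyl (5R)-5-(2-iodoethyl)-2,5-dimethyl-4,5-dihydrofuran-3-carboxylate | ICC[C@@]1(C)CC(C(=O)OC)=C(C)O1 | intermediate
10 | methyl (1R,4S)-1,4-dimethyl-7-oxabicyclo[2.2.1]heptane-2-carboxylate (C2 epimers) | COC(=O)C1C[C@]2(C)CC[C@@]1(C)O2 | intermediate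
11 | methyl (1R,4S)-1,4-dimethyl-2-(phenylselanyl)-7-oxabicyclo[2.2.1]heptane-2-carboxylate | COC(=O)C1([Se]c3ccccc3)C[C@]2(C)CC[C@@]1(C)O2 | intermediate
12 | methyl (1R,4S)-1,4-dimethyl-7-oxabicyclo[2.2.1]hept-2-ene-2-carboxylate | COC(=O)C1=C[C@]2(C)CC[C@@]1(C)O2 | intermediate
13 | [methoxy((1R,3R,4S)-1,3,4-trimethyl-7-oxabicyclo[2.2.1]heptan-2-ylidene)methoxy]trimethylsilane | COC(O[Si](C)(C)C)=C1[C@@H](C)[C@]2(C)CC[C@@]1(C)O2 | intermediate
14 | methyl (1R,2R,3R,4S)-1,3,4-trimethyl-7-oxabicyclo[2.2.1]heptane-2-carboxylate (3-exo-methyl, 2-endo-ester) | COC(=O)[C@@H]1[C@@H](C)[C@]2(C)CC[C@@]1(C)O2 | intermediate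
15 | [(1R,2S,3R,4S)-1,3,4-trimethyl-7-oxabicyclo[2.2.1]heptan-2-yl]methanol | OC[C@@H]1[C@@H](C)[C@]2(C)CC[C@@]1(C)O2 | intermediate
16 | (1R,2R,3R,4S)-2-(iodomethyl)-1,3,4-trimethyl-7-oxabicyclo[2.2.1]heptane | IC[C@@H]1[C@@H](C)[C@]2(C)CC[C@@]1(C)O2 | intermediate
17 | (S)-(+)-linalool | C=C[C@@](C)(O)CCC=C(C)C | starting material
18 | (2E,6S)-2,6-dimethylocta-2,7-diene-1,6-diol | C=C[C@@](C)(O)CC/C=C(\C)CO | intermediate
19 | (3S,6E)-8-chloro-3,7-dimethylocta-1,6-dien-3-ol | C=C[C@@](C)(O)CC/C=C(\C)CCl | intermediate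
20 | {[(1R,2R,3R,4S)-1,3,4-trimethyl-7-oxabicyclo[2.2.1]heptan-2-yl]methyl}magnesium iodide | I[Mg]C[C@@H]1[C@@H](C)[C@]2(C)CC[C@@]1(C)O2 | intermediate
21 | bromomagnesium (3S,6E)-8-chloro-3,7-dimethylocta-1,6-dien-3-olate | C=C[C@@](C)(O[Mg]Br)CC/C=C(\C)CCl | intermediate
22 | (3S,6E)-3,7-dimethyl-9-[(1R,2R,3R,4S)-1,3,4-trimethyl-7-oxabicyclo[2.2.1]heptan-2-yl]nona-1,6-dien-3-ol | C=C[C@@](C)(O)CC/C=C(\C)CC[C@@H]1[C@@H](C)[C@]2(C)CC[C@@]1(C)O2 | intermediate
23 | dactylopyranoid | C=C[C@]1(C)CC[C@@H](Br)[C@](C)(CC[C@@H]2[C@@H](C)[C@]3(C)CC[C@@]2(C)O3)O1 | target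

**Step count.** Total: 14 steps. Longest linear sequence: 12 steps (steps 1–10, 13, 14).

**Steps most likely to fail**

Step 6. The primary radical may take up hydrogen before it closes onto the tetrasubstituted, oxygen-bearing alkene carbon, giving the simply reduced ethyl compound. The fallback sets out from 9 and uses a ring-forming alkyl Heck reaction (Pd(PPh3)4 (cat.), 1,2,2,6,6-pentamethylpiperidine, benzene, 110 °C). No hydrogen donor is present; the organopalladium/radical pair either cyclises or recombines, and the sequence ends by β-hydride elimination from C3. This should give enoate 12 directly, so the route is rejoined at 12 and step 7 is bypassed. No compound outside the list arises (F0).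

Step 8. Conjugate addition at C3, next to the quaternary bridgehead, may be slow, which leaves the metal enolate time to expel the bridging alkoxide and open the oxygen bridge. The fallback sets out from 12 and moves the addition to a more electrophilic acceptor. Reduction with i-Bu2AlH (CH2Cl2, −78 °C) should give [(1R,4S)-1,4-dimethyl-7-oxabicyclo[2.2.1]hept-2-en-2-yl]methanol F1, and MnO2 oxidation the enal (1R,4S)-1,4-dimethyl-7-oxabicyclo[2.2.1]hept-2-ene-2-carbaldehyde F2. Me2CuLi with Me3SiCl at −78 °C should add on the exo face and be trapped as the trimethylsilyl enol ether F3. Mild acid should then give (1R,2R,3R,4S)-1,3,4-trimethyl-7-oxabicyclo[2.2.1]heptane-2-carbaldehyde F4 by exo protonation. NaBH4 in MeOH returns the route at alcohol 15, so step 9 is not needed.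

Step 14. Facial selectivity of bromonium formation is likely to be poor because the controlling centres are remote, and 5-exo closure competes. The fallback sets out from 22 and uses reagent control. Shi epoxidation (D-fructose-derived ketone expected, KHSO5, K2CO3 buffer, MeCN/H2O, 0 °C) of the trisubstituted alkene should give (3S)-3-methyl-5-[(2R,3R)-3-methyl-3-{2-[(1R,2R,3R,4S)-1,3,4-trimethyl-7-oxabicyclo[2.2.1]heptan-2-yl]ethyl}oxiran-2-yl]pent-1-en-3-ol F5. Camphorsulfonic acid (cat.) should then induce the favoured 5-exo opening with inversion at the secondary carbon, giving (2R)-2-[(2S,5S)-5-methyl-5-vinyloxolan-2-yl]-4-[(1R,2R,3R,4S)-1,3,4-trimethyl-7-oxabicyclo[2.2.1]heptan-2-yl]butan-2-ol F6. Ionisation of its tertiary alcohol in the presence of bromide (Ph3P, CBr4, 2,6-di-tert-butylpyridine, CH2Cl2) should let the ring oxygen participate, forming a bicyclic oxonium ion that bromide opens at the secondary carbon. This oxolane-to-oxane ring expansion inverts both carbons and should arrive at 23 with the oxane C2 and C3 configurations fixed by the epoxidation catalyst.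

**Further compounds**
F0 | step 6 | none | none
F1 | step 8 | [(1R,4S)-1,4-dimethyl-7-oxabicyclo[2.2.1]hept-2-en-2-yl]methanol | OCC1=C[C@]2(C)CC[C@@]1(C)O2
F2 | step 8 | (1R,4S)-1,4-dimethyl-7-oxabicyclo[2.2.1]hept-2-ene-2-carbaldehyde | O=CC1=C[C@]2(C)CC[C@@]1(C)O2
F3 | step 8 | trimethyl{[(1R,3R,4S)-1,3,4-trimethyl-7-oxabicyclo[2.2.1]heptan-2-ylidene]methoxy}silane | C[Si](C)(C)OC=C1[C@@H](C)[C@]2(C)CC[C@@]1(C)O2
F4 | step 8 | (1R,2R,3R,4S)-1,3,4-trimethyl-7-oxabicyclo[2.2.1]heptane-2-carbaldehyde | O=C[C@@H]1[C@@H](C)[C@]2(C)CC[C@@]1(C)O2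
F5 | step 14 | (3S)-3-methyl-5-[(2R,3R)-3-methyl-3-{2-[(1R,2R,3R,4S)-1,3,4-trimethyl-7-oxabicyclo[2.2.1]heptan-2-yl]ethyl}oxiran-2-yl]pent-1-en-3-ol | C=C[C@@](C)(O)CC[C@H]1O[C@]1(C)CC[C@@H]2[C@@H](C)[C@]3(C)CC[C@@]2(C)O3
F6 | step 14 | (2R)-2-[(2S,5S)-5-methyl-5-vinyloxolan-2-yl]-4-[(1R,2R,3R,4S)-1,3,4-trimethyl-7-oxabicyclo[2.2.1]heptan-2-yl]butan-2-ol | C=C[C@]1(C)CC[C@H](O1)[C@](C)(O)CC[C@@H]2[C@@H](C)[C@]3(C)CC[C@@]2(C)O3
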